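**Strategy.** The target is a para-depside: ring A (everninic acid) esterifies the C4' oxygen of ring B, a 6'-pentyl-2',4'-dihydroxybenzoic acid. Ring B is not bought but built: its C1' carboxyl, meta-related C2' and C4' oxygens and C6' pentyl group map exactly onto dibenzyl malonate plus (E)-non-3-en-2-one. One pot forges the C1'–C6' bond (conjugate addition) and the C2'–C3' bond (Claisen closure), giving a benzyl 2,4-dioxo-6-pentylcyclohexanecarboxylate. Bromine-mediated aromatisation then delivers benzyl olivetolate, whose free C4' hydroxyl (the C2' hydroxyl is chelated to the ester) is acylated by O-benzyl everninoyl chloride; one hydrogenolysis removes both benzyl groups.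

Key step: step 1

Assumption: everninic acid (2-hydroxy-4-methoxy-6-methylbenzoic acid) is taken as purchasable; ring B is numbered C1' (carboxyl-bearing), C2' (hydroxyl), C3', C4' (depside oxygen), C5', C6' (pentyl).

**Step 1**
Reactants: 1 dibenzyl malonate; 2 (E)-non-3-en-2-one
Product: 4 racemic benzyl 2,4-dioxo-6-pentylcyclohexane-1-carboxylate, via Michael adduct 3 (not isolated)
Conditions: NaOCH2Ph (1.1 equiv, 1 M in BnOH), THF, 0 °C to reflux; then 1 M HCl, 0 °C
Reagents that add atoms: none
Why: Benzyloxide deprotonates malonate 1, and the soft, stabilised anion adds in conjugate fashion to C4 of enone 2 (the carbon bearing the pentyl chain), forming the C1'–C6' bond and adduct 3. Proton transfer gives the terminal methyl-ketone enolate, which attacks one benzyl ester carbonyl in a Dieckmann-type Claisen condensation (6-exo-trig closure), forming the C2'–C3' bond, closing the carbocycle of ring B and expelling benzyloxide. The closest known reaction type is the Michael–Claisen annulation of dialkyl malonates with alk-3-en-2-ones to 6-alkyl-2,4-dioxocyclohexanecarboxylates, the standard entry to 5-alkylresorcinol carboxylates; only the ester alkyl group is new here. The stereocentres created at C1' and C6' are not controlled (C1' is epimerisable, so the trans isomer should predominate) and need not be, because both are destroyed on aromatisation. The step needs 1,4- over 1,2-addition and six-membered closure: the soft malonate nucleophile secures the former, the latter is secured because the internal ketone enolate could only form a four-membered ring, and irreversible deprotonation of the strongly acidic cyclic dione should pull all equilibria forward. Using the alkoxide that matches the ester avoids ester scrambling, and THF keeps the amount of high-boiling benzyl alcohol small.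

**Step 2**
Reactants: 4 racemic benzyl 2,4-dioxo-6-pentylcyclohexane-1-carboxylate
Product: 6 benzyl 2,4-dihydroxy-6-pentylbenzoate, via 3-bromo dione 5 (not isolated)
Conditions: Br2 (1.0 equiv), DMF, 0 °C; then 70 °C
Reagents that add atoms: none
Why: Electrophilic bromination of the enolised dione followed by HBr-mediated dehydrobromination and tautomerisation (the classical bromine/DMF aromatisation of 2,4-dioxocyclohexanecarboxylates to 2,4-dihydroxybenzoates) should erase both transient stereocentres, and the benzyl ester should tolerate the DMF-buffered HBr at this moderate temperature.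

**Step 3**
Reactants: 7 everninic acid; 8 benzyl bromide
Product: 9 benzyl 2-(benzyloxy)-4-methoxy-6-methylbenzoate
Conditions: BnBr (2.4 equiv), K2CO3 (3 equiv), DMF, 60 °C
Reagents that add atoms: benzyl bromide (8), BrCc1ccccc1
Why: Double SN2 O-alkylation (Williamson ether synthesis at the phenol, carboxylate alkylation at the acid) should proceed cleanly because no other nucleophilic site is present.

**Step 4**
Reactants: 9 benzyl 2-(benzyloxy)-4-methoxy-6-methylbenzoate
Product: 10 2-(benzyloxy)-4-methoxy-6-methylbenzoic acid
Conditions: KOH (5 equiv), DMSO–H2O (4:1), 90 °C; then 1 M HCl, 0 °C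
Reagents that add atoms: potassium hydroxide, [K+].[OH-]
Why: Saponification with poorly solvated hydroxide in aqueous DMSO should overcome the di-ortho hindrance of the ester, while the benzyl and methyl aryl ethers are inert to base.

**Step 5**
Reactants: 10 2-(benzyloxy)-4-methoxy-6-methylbenzoic acid; 6 benzyl 2,4-dihydroxy-6-pentylbenzoate
Product: 12 benzyl 4-{[2-(benzyloxy)-4-methoxy-6-methylbenzoyl]oxy}-2-hydroxy-6-pentylbenzoate, via acid chloride 11 (not isolated)
Conditions: (COCl)2 (1.2 equiv), DMF (cat.), CH2Cl2, 0 °C to rt, concentrate; then 6 (1.0 equiv), K2CO3 (1.5 equiv), acetone, 0 °C to rt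
Reagents that add atoms: none
Why: Vilsmeier-type acid chloride formation followed by Schotten–Baumann-type acylation of the phenoxide should be selective for O4', because the C4' hydroxyl para to the ester is the more acidic and unhindered phenol whereas the C2' hydroxyl is hydrogen-bonded to and flanked by the benzyl ester (the usual para-depside selectivity).

**Step 6**
Reactants: 12 benzyl 4-{[2-(benzyloxy)-4-methoxy-6-methylbenzoyl]oxy}-2-hydroxy-6-pentylbenzoate
Product: 13 2-hydroxy-4-[(2-hydroxy-4-methoxy-6-methylbenzoyl)oxy]-6-pentylbenzoic acid (target, CNP0313373.0)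
Conditions: H2 (1 atm), Pd/C (palladium on carbon, 10 wt% Pd), EtOAc, rt
Reagents that add atoms: none
Why: Catalytic hydrogenolysis cleaves the benzyl ester and the benzyl aryl ether in one operation under neutral conditions at room temperature, which should leave the depside aryl ester intact and avoid decarboxylation of the liberated salicylic-type acid.

**Compound list**
1 | dibenzyl malonate | O=C(CC(=O)OCc1ccccc1)OCc1ccccc1 | starting material
2 | (E)-non-3-en-2-one | CCCCC/C=C/C(C)=O | starting material
3 | dibenzyl 2-(2-oxononan-4-yl)malonate (racemic Michael adduct) | CCCCCC(CC(C)=O)C(C(=O)OCc1ccccc1)C(=O)OCc1ccccc1 | intermediate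
4 | benzyl 2,4-dioxo-6-pentylcyclohexane-1-carboxylate (racemic, diastereomer mixture, drawn as the diketone tautomer) | CCCCCC1CC(=O)CC(=O)C1C(=O)OCc1ccccc1 | intermediate
5 | benzyl 3-bromo-2,4-dioxo-6-pentylcyclohexane-1-carboxylate (racemic, not isolated) | CCCCCC1CC(=O)C(Br)C(=O)C1C(=O)OCc1ccccc1 | intermediate
6 | benzyl 2,4-dihydroxy-6-pentylbenzoate (benzyl olivetolate) | CCCCCc1cc(O)cc(O)c1C(=O)OCc1ccccc1 | intermediate
7 | everninic acid (2-hydroxy-4-methoxy-6-methylbenzoic acid) | Cc1cc(OC)cc(O)c1C(=O)O | starting material
8 | benzyl bromide | BrCc1ccccc1 | starting material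
9 | benzyl 2-(benzyloxy)-4-methoxy-6-methylbenzoate | Cc1cc(OC)cc(OCc2ccccc2)c1C(=O)OCc1ccccc1 | intermediate
10 | 2-(benzyloxy)-4-methoxy-6-methylbenzoic acid | Cc1cc(OC)cc(OCc2ccccc2)c1C(=O)O | intermediate
11 | 2-(benzyloxy)-4-methoxy-6-methylbenzoyl chloride (not isolated) | Cc1cc(OC)cc(OCc2ccccc2)c1C(=O)Cl | intermediate
12 | benzyl 4-{[2-(benzyloxy)-4-methoxy-6-methylbenzoyl]oxy}-2-hydroxy-6-pentylbenzoate | CCCCCc1cc(OC(=O)c2c(C)cc(OC)cc2OCc2ccccc2)cc(O)c1C(=O)OCc1ccccc1 | intermediate
13 | 2-hydroxy-4-[(2-hydroxy-4-methoxy-6-methylbenzoyl)oxy]-6-pentylbenzoic acid | CCCCCc1cc(OC(=O)c2c(C)cc(OC)cc2O)cc(O)c1C(=O)O | target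

**Totals.** Total step count: 6. Longest linear sequence: 4 steps (steps 1, 2, 5, 6 from 1 and 2; equally steps 3, 4, 5, 6 from 7).

**Steps most likely to fail**

Step 2 (aromatisation of 4). The resorcinol ring, once formed, may be brominated further. The benzyl ester may also be lost through acid at the temperature needed for dehydrobromination, after which the acid would decarboxylate. The fallback inverts the order of acylation and aromatisation. It sets out from 4 and from acid chloride 11 (made from 10 as in step 5). O-Acylation of the vinylogous acid at the unhindered C4' oxygen (Et3N, CH2Cl2, 0 °C) should give the enol ester benzyl 4-{[2-(benzyloxy)-4-methoxy-6-methylbenzoyl]oxy}-2-oxo-6-pentylcyclohex-3-ene-1-carboxylate F1. With C3' deactivated, the most acidic C–H left is C1' of the beta-keto ester. N-Bromosuccinimide with Et3N should therefore give the tertiary bromide benzyl 1-bromo-4-{[2-(benzyloxy)-4-methoxy-6-methylbenzoyl]oxy}-2-oxo-6-pentylcyclohex-3-ene-1-carboxylate F2. Amine-promoted E2 loss of HBr across C1'–C6' and tautomerisation should then give the phenol. The sequence comes back to the route at 12, bypassing steps 2 and 5 without strong acid or heating.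

Step 5 (depside coupling). Acylation by the di-ortho-substituted acid chloride may be sluggish, which could allow competing acylation at the chelated C2' hydroxyl or diacylation under basic conditions. The fallback changes from a base-mediated phenoxide acylation to an acid-mediated mixed-anhydride coupling. It sets out from 10 and 6. Trifluoroacetic anhydride in toluene at room temperature should convert 10 into 2-(benzyloxy)-4-methoxy-6-methylbenzoic trifluoroacetic anhydride F3. This acylium-like donor is little affected by ortho hindrance and should react with the neutral, non-chelated C4' phenol while the hydrogen-bonded C2' hydroxyl stays inert. The fallback comes back to the route at 12.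

Step 1 (Michael–Claisen annulation). Ring closure may be incomplete, or enone 2 may oligomerise or undergo retro-Michael loss under stoichiometric alkoxide at reflux. The fallback separates the two bond formations. It sets out from 1 and 2. A Michael addition with catalytic base (K2CO3, catalytic Bu4NBr, toluene, rt) should give adduct 3, which is isolated. A separate Dieckmann cyclisation with NaH (THF, catalytic BnOH, 0 °C to reflux; then HCl) should then close the ring. The fallback comes back to the route at 4 and makes no compound outside the list (F0).

**Further compounds**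
F1 | step 2 | benzyl 4-{[2-(benzyloxy)-4-methoxy-6-methylbenzoyl]oxy}-2-oxo-6-pentylcyclohex-3-ene-1-carboxylate (racemic) | CCCCCC1CC(OC(=O)c2c(C)cc(OC)cc2OCc2ccccc2)=CC(=O)C1C(=O)OCc1ccccc1
F2 | step 2 | benzyl 1-bromo-4-{[2-(benzyloxy)-4-methoxy-6-methylbenzoyl]oxy}-2-oxo-6-pentylcyclohex-3-ene-1-carboxylate (racemic) | CCCCCC1CC(OC(=O)c2c(C)cc(OC)cc2OCc2ccccc2)=CC(=O)C1(Br)C(=O)OCc1ccccc1
F3 | step 5 | 2-(benzyloxy)-4-methoxy-6-methylbenzoic trifluoroacetic anhydride | Cc1cc(OC)cc(OCc2ccccc2)c1C(=O)OC(=O)C(F)(F)F
F0 | step 1 | none | none
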